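The runs stem from a simulated flask from invented constants; noise was put on by code.

**The question.** What share of its substrate does ash turn into target by 12 min, and what are the two orders at the cedar charge?

all flasks: free catalyst 6.00 × 10⁻⁴ M

|  | substrate | partner | time |
|---|---|---|---|
| cedar | 0.300 M | 0.300 M |  |
| maple | 0.150 M | 0.300 M |  |
| larch | 0.300 M | 0.150 M |  |
| ash | 0.300 M | 0.0650 M | 12 min |

- cedar run (time / min: [target] / M): 2.0: 0.0351; 4.0: 0.0571; 6.0: 0.0672; 8.0: 0.0736; 10: 0.0782; 12: 0.0787
- maple run (time / min: [target] / M): 2.0: 0.0243; 4.0: 0.0383; 6.0: 0.0508; 8.0: 0.0590; 10: 0.0640; 12: 0.0697
- larch run (time / min: [target] / M): 2.0: 0.0267; 4.0: 0.0358; 6.0: 0.0377; 8.0: 0.0402; 10: 0.0402; 12: 0.0400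

(readings scatter by 9 × 10⁻⁴ M)

- the exponent of [partner] in the starting rate at the charge of the cedar run (at the point where two percent of the substrate have become target)
- the exponent of [substrate] in the starting rate at the charge of the cedar run (at the point where two percent of the substrate have become target) (one fixed amount of target, the same in the runs compared)
- target in the ash run at 12 min, as a share of the substrate charged

- Overall: substrate + partner -> target, with free catalyst as catalyst.
- Constant volume, constant temperature.
- A reading of a species includes what of it is bound.
- "The second partner" is partner.
- An order is taken over about fifteen percent of the charge, up and down.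

**Bench rule.** I start from the limiting reagent. In ash the partner is the smaller charge, 0.0650 M against 0.300 M of substrate, so the rule caps ash at 21.7 % of its substrate.

**Its border.** Larch also has partner as its smaller charge, and its readings stop short of that cap. The last larch reading over the larch partner charge is 26.7 %, and I call that ratio the stall share. The last larch reading leaves 0.110 M of partner unused. The same ratio in cedar reads 26.2 %: at equal substrate, twice the partner gives twice the last reading.

**Ash reckoned.** The gap to the last larch reading shrinks from 0.0400 M to 0.0133 M in the first 2.0 min, which reads as a lifetime of 1.82 min. I lend that lifetime to ash, since larch has the lowest partner charge of the three runs, and 12 min is then 6.59 lifetimes. So my estimate puts ash at its plateau: 0.0174 M of target, or 5.79 % of its substrate.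

**The forecast.** It gives 5.8 % for ash, with orders 0.65 in substrate and 0.2 in partner. Its ground is this: “The plateau is therefore about 26.5% of the partner charge and does not depend on substrate.” I have no reckoning of my own for the orders, and on ash we stand together.

**The result.** Ash gives 5.87 %, and the orders are 0.68 in substrate and −0.068 in partner, the latter lower than the forecast's 0.2.

    free catalyst + substrate → catalyst-substrate complex (702.0 M⁻¹ min⁻¹)
    catalyst-substrate complex + partner → target + free catalyst (405.0 M⁻¹ min⁻¹)
    catalyst-substrate complex → spent catalyst + substrate (0.7680 min⁻¹)
    free catalyst + partner ⇌ idle catalyst-reagent complex, settled at all times (8.290 M⁻¹)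

**Share again.** At 12 min ash stands at 27.1 % of its partner charge, beside the stall share of 26.7 % read in larch. The stall share of the maple partner charge comes to 0.0800 M, more than the 0.0750 M that is half of the maple substrate, and the maple run reaches that half at 17.5 min.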